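The numbers were chosen freely; no experiment stands behind them.

Counting couplings could not give me the links: a first end group that misses its partner can still take a link away in the side reaction.

    first end groups + second end groups → links (k1 = 0.53 L mol⁻¹ s⁻¹)
    second end groups + third end groups → links of the second sort (k2 = 0.25 L mol⁻¹ s⁻¹)
    links ⇌ isomer of the product (K3 = 0.75, k3 = 0.047 s⁻¹)
    first end groups + links → side product (k4 = 0.098 L mol⁻¹ s⁻¹)
    third end groups + protic impurity → quenched substrate (k5 = 0.12 L mol⁻¹ s⁻¹)

| flask | first end groups | second end groups | third end groups | protic impurity | time | remark |
|---|---|---|---|---|---|---|
| west | 0.22 M | 0.950 equiv | 1.00 equiv | 0.0660 M | 5.0 min | everything together at the start |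
| south-west | 0.22 M (fed, over 3.0 min) | 0.950 equiv | 1.00 equiv | 0.0660 M | 5.0 min | all else is in the flask from the start; the feed brings no volume worth counting |
| north-east | 0.22 M | 0.950 equiv | 1.00 equiv (fed, over 3.0 min) | 0.0660 M | 5.0 min | all else is in the flask from the start; the feed brings no volume worth counting |

- in percentages every species weighs as the first end groups in it: one side product counts as two
- run time (west): 5.0 min

1. the flask with the highest amount of links, in percent of the first end groups charged ("all alike" if they lie within 1.5 percentage points) (west / south-west / north-east / all alike)
2. final links, as a percentage of the first end groups charged, in west
3. final links, as a percentage of the first end groups charged, in south-west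
4. final links, as a percentage of the first end groups charged, in north-east

I followed p, the fraction of the first end groups charged that couples. Once the first end groups have gone, each has either coupled or entered side product, and each side product also consumes a link, so links plus isomer equal twice p less one. That even case, p of one half, is the zero of my scale. Second end groups divide according to the selectivity factor, the ratio of the two coupling constants, 2.12, times first over third end groups present. With equal amounts in west, this gave a margin, twice p less one, of 0.291.

I let a slow feed shift that ratio by the dosing number 20, the feed time over the lifetime of first end groups. The margin therefore became 0.856 in north-east and −0.817 in south-west. I ranked north-east first.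

Then I tested the number. The isomer relaxation in north-east, 0.105 min, is short against 5.0 min, so I gave links their equilibrium portion of the margin: 16.6 % in west and 48.9 % in north-east. The negative margin in south-west gave me no positive figure for links. Yet the margin holds no side-reaction rate, so I trusted its sign more than its size.

The forecast gave north-east, with 21 %, 8 % and 41 % for west, south-west and north-east, its north-east figure below mine; its ground for that flask was feeding third end groups, “leaving little first end group to attack the links”.

The simulation gave 16.6 %, 3.78 % and 36.3 % in that order, with north-east highest. In north-east, the coupling had 97 % of its turnover behind it at 1.00 min while third end groups were still being fed, and at 3.00 min first end groups stood at 2.31 % and side product at 32.7 %. Links plus isomer less remaining first end groups read a margin of 62.7 % in north-east at 5.00 min, against my 85.6 %. With 3.80 equiv of second end groups, a north-east neighbour has p capped at the whole charge, so I reckoned a margin of 100 % and links of 57.1 %. It read 95.0 % and ended with links at 54.3 %.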